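## Retrosynthetic overview

1. Using isochromene numbering (C1, O2, C3 … C8a), the target is cut at C5–C6, O2–C1 and C4a–C8a. This gives an acyclic chiral enaminone thioester (C1, C6–C8a, octanoate already in place) and a C11 ynone (O2, C3–C5, heptyl chain).
2. Both rings close in one flask. The pyran ring (ring B) forms first: Michael addition, then the ketone oxygen closes onto C1 with loss of Me2NH to give a 4-methylpyrylium/anhydrobase. The carbocycle (ring A) forms second: the exocyclic CH2 (C5) is acylated by the thioester (C6).
3. The enaminone is the acetyl-aminomethylenated form of an α-octanoyloxy-α-methyl β-keto thioester; its ketone becomes C8 and its thioester becomes C6.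
4. The only stereocentre (C7, R) is set on the acyclic β-keto thioester by catalytic enantioselective α-octanoyloxylation, which also installs the ester. It is quaternary and is not touched afterwards.
5. Commercial inputs: a C4 β-keto thioester, MeI, dioctanoyl peroxide, DMF dimethyl acetal, octanoyl chloride and a silylpropyne.

Assumption: the diamine catalyst of step 2 is used as the antipode that gives the (S)-configured product (both antipodes are made from D- or L-tert-leucine); the sense of induction has not been established for this substrate and is confirmed by chiral HPLC and optical rotation on the first run.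

## Route

Step 1
Reactants: 1 S-tert-butyl 3-oxobutanethioate (S-tert-butyl acetothioacetate); 2 iodomethane
Product: 3 S-tert-butyl 2-methyl-3-oxobutanethioate (racemic)
Conditions: K2CO3 (1.2 equiv), MeI (1.05 equiv), acetone, 23 °C
Reagents that add atoms: iodomethane 2, CI
Why: The doubly activated methylene of the β-keto thioester is deprotonated by K2CO3 and the enolate is C-methylated by MeI (SN2 alkylation of an active methylene compound); the new centre is racemic and is made quaternary in step 2.

Step 2
Reactants: 3 S-tert-butyl 2-methyl-3-oxobutanethioate; 4 dioctanoyl peroxide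
Product: 5 S-tert-butyl (2S)-2-methyl-2-(octanoyloxy)-3-oxobutanethioate
Conditions: 4 (1.3 equiv), H2NCH(t-Bu)CH2NEt2·CF3SO3H (20 mol%, antipode per the assumption), BHT (10 mol%), MeCN, 25 °C, dark
Reagents that add atoms: dioctanoyl peroxide 4, CCCCCCCC(=O)OOC(=O)CCCCCCC
Why: Proposed new method: the chiral primary amine condenses with the acetyl ketone to a hydrogen-bonded enamine whose C2 attacks the O–O bond of the diacyl peroxide on the face directed by the protonated tertiary amine, and iminium hydrolysis releases the quaternary α-acyloxy ketone, so the C7 stereocentre of the target is set here by catalyst control; the closest known reaction type is the chiral-primary-amine-catalysed asymmetric α-benzoyloxylation of β-ketocarbonyl compounds with dibenzoyl peroxide, of which this is the aliphatic-peroxide, thioester variant.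

Step 3
Reactants: 5 S-tert-butyl (2S)-2-methyl-2-(octanoyloxy)-3-oxobutanethioate; 6 N,N-dimethylformamide dimethyl acetal
Product: 7 S-tert-butyl (2S,4E)-5-(dimethylamino)-2-methyl-2-(octanoyloxy)-3-oxopent-4-enethioate
Conditions: Me2NCH(OMe)2 (1.5 equiv), toluene, 70 °C, MeOH swept out with N2
Reagents that add atoms: N,N-dimethylformamide dimethyl acetal 6, COC(OC)N(C)C
Why: The acetyl methyl group, the only enolisable ketone position, condenses with the amide acetal (enaminone formation with loss of two MeOH) to give the E-vinylogous amide that supplies C1 and makes C8a nucleophilic; the quaternary stereocentre has no α-hydrogen and is unaffected.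

Step 4
Reactants: 8 octanoyl chloride; 9 trimethyl(prop-1-yn-1-yl)silane (1-(trimethylsilyl)propyne)
Product: 10 undec-2-yn-4-one
Conditions: AlCl3 (1.1 equiv), CH2Cl2, 0 °C; ice/aq HCl quench
Reagents that add atoms: trimethyl(prop-1-yn-1-yl)silane 9, CC#C[Si](C)(C)C
Why: Friedel–Crafts-type acylation of an alkynylsilane: the acylium ion attacks the silicon-bearing alkyne carbon (β-silyl cation stabilisation) and loss of Me3SiCl gives the ynone regiospecifically.

Step 5
Reactants: 7 S-tert-butyl (2S,4E)-5-(dimethylamino)-2-methyl-2-(octanoyloxy)-3-oxopent-4-enethioate; 10 undec-2-yn-4-one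
Product: 13 (7R)-3-heptyl-7-methyl-6,8-dioxo-7,8-dihydro-6H-isochromen-7-yl octanoate, via aminodienone 11 (not isolated), via methylenepyran 12 (not isolated)
Conditions: 10 (1.2 equiv), toluene–AcOH (5:1), 4 Å MS, 60 °C, 6 h; then 23 °C, AgOCOCF3 (1.3 equiv), dark, 2 h
Reagents that add atoms: undec-2-yn-4-one 10, CC#CC(=O)CCCCCCC
Why: Proposed new method: acid-mediated Michael addition of the enaminone α-carbon (C8a) to the ynone β-carbon (C4a), as in the first stage of a Bohlmann–Rahtz heteroannulation, gives 5-aminopentadienone 11, whose ketone oxygen closes onto C1 with loss of Me2NH (the classical aminopentadienone-to-pyrylium cyclisation) to give a 4-methylpyrylium in equilibrium with anhydrobase 12, and the exocyclic methylene carbon (C5), the normal acylation site of pyrylium anhydrobases because attack there restores the aromatic cation, then attacks the silver-activated S-tert-butyl thioester (Masamune-type acyl transfer) in a six-membered closure and loses a proton to give the azaphilone; the quaternary C7 centre is a spectator, so (2S)-7 maps onto (7R)-13 (the descriptor changes only because the CIP ranking of the two carbonyl arms is reversed).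

## Compound list

1 | S-tert-butyl 3-oxobutanethioate | CC(=O)CC(=O)SC(C)(C)C | starting material
2 | iodomethane | CI | starting material
3 | S-tert-butyl 2-methyl-3-oxobutanethioate (racemic) | CC(=O)C(C)C(=O)SC(C)(C)C | intermediate
4 | dioctanoyl peroxide | CCCCCCCC(=O)OOC(=O)CCCCCCC | starting material
5 | S-tert-butyl (2S)-2-methyl-2-(octanoyloxy)-3-oxobutanethioate | CCCCCCCC(=O)O[C@](C(C)=O)(C)C(=O)SC(C)(C)C | intermediate
6 | N,N-dimethylformamide dimethyl acetal | COC(OC)N(C)C | starting material
7 | S-tert-butyl (2S,4E)-5-(dimethylamino)-2-methyl-2-(octanoyloxy)-3-oxopent-4-enethioate | CCCCCCCC(=O)O[C@](C(=O)/C=C/N(C)C)(C)C(=O)SC(C)(C)C | intermediate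
8 | octanoyl chloride | CCCCCCCC(=O)Cl | starting material
9 | trimethyl(prop-1-yn-1-yl)silane | CC#C[Si](C)(C)C | starting material
10 | undec-2-yn-4-one | CC#CC(=O)CCCCCCC | intermediate
11 | S-tert-butyl (2S)-4-[(dimethylamino)methylidene]-2,5-dimethyl-2-(octanoyloxy)-3,7-dioxotetradec-5-enethioate (Michael adduct, interconverting double-bond isomers, not isolated) | CCCCCCCC(=O)O[C@](C(=O)C(=CN(C)C)C(C)=CC(=O)CCCCCCC)(C)C(=O)SC(C)(C)C | intermediate
12 | S-tert-butyl (2S)-3-(6-heptyl-4-methylidene-4H-pyran-3-yl)-2-methyl-2-(octanoyloxy)-3-oxopropanethioate (anhydrobase of the 4-methylpyrylium acetate, not isolated) | CCCCCCCC(=O)O[C@](C(=O)C1=COC(CCCCCCC)=CC1=C)(C)C(=O)SC(C)(C)C | intermediate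
13 | (7R)-3-heptyl-7-methyl-6,8-dioxo-7,8-dihydro-6H-isochromen-7-yl octanoate | CCCCCCCC(=O)O[C@]1(C)C(=O)C=C2C=C(CCCCCCC)OC=C2C1=O | target

## Step count and risks

Total steps: 5. Longest linear sequence: 4 (steps 1, 2, 3, 5); step 4 is a one-step side branch.

Steps most likely to fail:

Step 5. Three things can go wrong. The enaminone and ynone may combine by [2+2] addition and ring opening instead of Michael addition. The aminodienone may close through the heptyl α-carbon to a phenol instead of through oxygen. The anhydrobase may not acylate cleanly. In that case the ring order is reversed and the stages are separated, setting out from 7 and 10. They are combined in EtOH at 50 °C and the Michael adduct 11 is isolated. LiN(SiMe3)2 (THF, −78 to 0 °C) then gives the extended dienolate of the enone, whose γ-carbon (C5) attacks the thioester in a vinylogous Dieckmann cyclisation. This gives the carbocycle [(1R)-3-[(dimethylamino)methylidene]-1-methyl-2,6-dioxo-4-(2-oxononylidene)cyclohexyl] octanoate F1. CF3CO2H in CH2Cl2 then closes the pyran ring (enol oxygen onto the aminomethylene carbon, loss of dimethylamine), and the route is rejoined at 13.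

Step 2. The aliphatic peroxide may react sluggishly or the thioester may give low ee. Catalytic stereocontrol is then replaced by resolution, setting out from 3. Its sodium enolate (NaH, THF, 0 °C) is acyloxylated with 4 (classical enolate–diacyl peroxide reaction) to give racemic S-tert-butyl 2-methyl-2-(octanoyloxy)-3-oxobutanethioate F2. The enantiomers are separated by preparative chiral SFC, and the (S)-enantiomer rejoins the route as 5.

Step 3. Methanol and methoxide from the amide acetal may cleave the activated tertiary octanoate or the thioester. C1 is then introduced by an electrophilic instead of a basic aminomethylenation, setting out from 5. Me3SiOTf/Et3N (CH2Cl2, 0 °C) gives the silyl enol ether S-tert-butyl (2S)-2-methyl-2-(octanoyloxy)-3-[(trimethylsilyl)oxy]but-3-enethioate F3. Treatment with (chloromethylene)dimethyliminium chloride and then Et3N gives the enaminone, and the route is rejoined at 7.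

## Further compounds

F1 | step 5 | [(1R)-3-[(dimethylamino)methylidene]-1-methyl-2,6-dioxo-4-(2-oxononylidene)cyclohexyl] octanoate | CCCCCCCC(=O)O[C@]1(C)C(=O)CC(=CC(=O)CCCCCCC)C(=CN(C)C)C1=O
F2 | step 2 | racemic S-tert-butyl 2-methyl-2-(octanoyloxy)-3-oxobutanethioate | CCCCCCCC(=O)OC(C)(C(C)=O)C(=O)SC(C)(C)C
F3 | step 3 | S-tert-butyl (2S)-2-methyl-2-(octanoyloxy)-3-[(trimethylsilyl)oxy]but-3-enethioate | CCCCCCCC(=O)O[C@](C(=C)O[Si](C)(C)C)(C)C(=O)SC(C)(C)C
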